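**Plan**

- Retrosynthesis first removes the two ring B side chains: the aryl–prenyl bond (Suzuki coupling) and the aryl–vinyl bond (Heck coupling), leaving a 3'-bromo-5'-iodo-4'-methoxyflavanone.
- Ring C is then cut at the aryl ketone bond C4–C4a, giving an (S)-3-aryl-3-(3,5-dihydroxyphenoxy)propanoic acid. This cut works because ring A carries oxygen at C5, C7 and C8a: the phloroglucinol ether of C2 has two equivalent ortho carbons, each activated by three oxygens, and either one gives the same chromanone.
- The ether bond O1–C2 is cut back to phloroglucinol and an (R)-β-hydroxy ester, and the C3–C4 bond to an aryl methyl ketone and diethyl carbonate.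
- Forward order: ring B is iodinated and O-methylated, the three-carbon chain is completed, ring A is attached through O1, ring C is closed by acylation, and the two acid-labile side chains are coupled last.
- The only stereocentre, C2, comes from catalyst-controlled transfer hydrogenation of the β-keto ester and is inverted once, (R) to (S), in the Mitsunobu etherification; the ring closure only has to preserve it.

Key step: step 7

Assumption: the (R,R)-TsDPEN ruthenium catalyst is taken to deliver hydride to the same ketone face as with simple aryl methyl ketones, giving the (R)-carbinol; should the sense prove opposite, the (S,S)-ligand is used with nothing else changed.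

**Route**

Step 1
Reactants: 1 3'-bromo-4'-hydroxyacetophenone
Product: 2 1-(3-bromo-4-hydroxy-5-iodophenyl)ethanone
Conditions: NIS (1.1 equiv), TsOH·H2O (0.1 equiv), MeCN, rt, dark
Reagents that add atoms: N-iodosuccinimide, O=C1CCC(=O)N1I
Why: Electrophilic aromatic iodination by acid-activated NIS should go to the only open position ortho to the phenol (para carries the acetyl group, the other ortho position bromine), the deactivated ring stopping at mono-iodination and the acidic medium avoiding haloform attack on the methyl ketone.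

Step 2
Reactants: 2 1-(3-bromo-4-hydroxy-5-iodophenyl)ethanone
Product: 3 1-(3-bromo-5-iodo-4-methoxyphenyl)ethanone
Conditions: MeI (1.5 equiv), K2CO3 (2 equiv), DMF, rt
Reagents that add atoms: iodomethane, CI
Why: Williamson O-methylation (SN2) of the acidic di-ortho-halophenoxide installs the 4'-methoxy group of the target and removes the phenol before the enolate, Mitsunobu and acylation steps.

Step 3
Reactants: 3 1-(3-bromo-5-iodo-4-methoxyphenyl)ethanone
Product: 4 ethyl 3-(3-bromo-5-iodo-4-methoxyphenyl)-3-oxopropanoate
Conditions: NaH (2.5 equiv), (EtO)2CO (3 equiv), THF, reflux; then 1 M HCl, 0 °C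
Reagents that add atoms: diethyl carbonate, CCOC(=O)OCC
Why: Crossed Claisen condensation (C-ethoxycarbonylation of the methyl ketone enolate) is driven to completion by irreversible deprotonation of the β-keto ester formed, and the aryl halides and aryl methyl ether are inert to NaH.

Step 4
Reactants: 4 ethyl 3-(3-bromo-5-iodo-4-methoxyphenyl)-3-oxopropanoate
Product: 5 ethyl (3R)-3-(3-bromo-5-iodo-4-methoxyphenyl)-3-hydroxypropanoate
Conditions: RuCl(p-cymene)[(R,R)-TsDPEN] (1 mol %), HCO2H/Et3N (5:2), EtOAc, 30 °C
Reagents that add atoms: none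
Why: Noyori asymmetric transfer hydrogenation passes hydride and proton from the ruthenium hydride–amine complex to the aryl ketone through a six-membered outer-sphere transition state in which the CH/π contact between the cymene ligand and the aryl ring fixes the face, so the (R,R)-ligand should set the (R)-carbinol, and the C–I and C–Br bonds are untouched because neither H2 nor a zerovalent metal is present.

Step 5
Reactants: 5 ethyl (3R)-3-(3-bromo-5-iodo-4-methoxyphenyl)-3-hydroxypropanoate; 6 phloroglucinol (anhydrous, 5 equiv)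
Product: 8 ethyl (3S)-3-(3-bromo-5-iodo-4-methoxyphenyl)-3-(3,5-dihydroxyphenoxy)propanoate, via alkoxyphosphonium phenoxide 7 (not isolated)
Conditions: PPh3 (1.5 equiv), DIAD (1.5 equiv, slow addition), THF, 0 °C to rt
Reagents that add atoms: none
Why: Mitsunobu etherification, in which the PPh3–DIAD betaine turns the carbinol into alkoxyphosphonium ion 7 and a phloroglucinol oxygen (pKa about 8.5, in excess so that only one of its three equivalent hydroxyls reacts) displaces it by SN2 with inversion, converting (R) into the (S) configuration needed at C2, the halogen-deactivated benzylic carbon resisting SN1 leakage.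

Step 6
Reactants: 8 ethyl (3S)-3-(3-bromo-5-iodo-4-methoxyphenyl)-3-(3,5-dihydroxyphenoxy)propanoate
Product: 9 (3S)-3-(3-bromo-5-iodo-4-methoxyphenyl)-3-(3,5-dihydroxyphenoxy)propanoic acid
Conditions: LiOH·H2O (4 equiv), THF/H2O (3:1), degassed, 0 °C to rt; then 1 M HCl to pH 3, 0 °C
Reagents that add atoms: lithium hydroxide, [Li+].[OH-]
Why: Saponification (BAc2 ester hydrolysis) at low temperature, in which the first equivalents of base form the phenoxide dianion and thereby make the aryloxy group a poor leaving group, so that E1cB loss of the ether should be suppressed and the C3 stereocentre is not involved.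

Step 7
Reactants: 9 (3S)-3-(3-bromo-5-iodo-4-methoxyphenyl)-3-(3,5-dihydroxyphenoxy)propanoic acid
Product: 11 (2S)-2-(3-bromo-5-iodo-4-methoxyphenyl)-5,7-dihydroxychroman-4-one, via mixed methanesulfonic anhydride 10 (not isolated)
Conditions: Eaton's reagent (P2O5 in MeSO3H, 1:10 w/w), 0 °C to rt, short reaction time; then ice-water
Reagents that add atoms: none
Why: Dehydration by P2O5 in methanesulfonic acid converts the acid into mixed anhydride 10, which ionises to an acylium ion that is attacked by the ring carbon ortho to the ether oxygen, and loss of a proton from the arenium ion restores ring A as the aryl ketone with its 5-hydroxyl hydrogen-bonded to the new carbonyl. The closest known reaction type is the intramolecular Friedel–Crafts (Hoesch-type) acylation of 3-aryloxypropanoic acids to chroman-4-ones in Eaton's reagent or polyphosphoric acid. Ring C closes as a six-membered ring by 6-exo attack at the acylium carbon (bond C4–C4a), the C=O staying outside the ring. No stereocentre is created; C2, set in steps 4 and 5, only has to survive, and none of its bonds is made or broken. Regioselectivity is not an issue because the 3,5-dihydroxyphenyl ether has two homotopic ortho carbons, each activated by three oxygen substituents, which is also why the closure should run cold and fast, before benzylic C2–O1 ionisation or retro-oxa-Michael cleavage can compete. Those racemising paths are further slowed by the bromine and iodine flanking the 4'-methoxy group, which twist it out of conjugation and make ring B electron-poor, and the acid-labile prenyl and tertiary allylic alcohol groups are not yet present.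

Step 8
Reactants: 11 (2S)-2-(3-bromo-5-iodo-4-methoxyphenyl)-5,7-dihydroxychroman-4-one; 12 2-methylbut-3-en-2-ol (3 equiv)
Product: 13 (2S)-2-{3-bromo-5-[(E)-3-hydroxy-3-methylbut-1-enyl]-4-methoxyphenyl}-5,7-dihydroxychroman-4-one
Conditions: Pd(OAc)2 (5 mol %), Bu4NCl (1 equiv), NaHCO3 (3 equiv), DMF, 50 °C, argon
Reagents that add atoms: none
Why: Mizoroki–Heck reaction under ligand-free Jeffery conditions, in which zerovalent palladium inserts into C–I far faster than into C–Br at 50 °C, the aryl group adds to the terminal alkene carbon and β-hydride elimination can only occur toward the benzylic hydrogen (the carbinol carbon has none), giving the (E)-styryl tertiary alcohol, while the weak base NaHCO3 should leave the flavanone closed.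

Step 9
Reactants: 13 (2S)-2-{3-bromo-5-[(E)-3-hydroxy-3-methylbut-1-enyl]-4-methoxyphenyl}-5,7-dihydroxychroman-4-one; 14 3-methylbut-2-enylboronic acid pinacol ester (2 equiv)
Product: 15 (2S)-5,7-dihydroxy-2-{3-[(E)-3-hydroxy-3-methylbut-1-enyl]-4-methoxy-5-(3-methylbut-2-enyl)phenyl}chroman-4-one
Conditions: Pd(dppf)Cl2·CH2Cl2 (5 mol %), K3PO4 (3 equiv), THF/H2O (10:1), degassed, 60 °C
Reagents that add atoms: none
Why: Suzuki–Miyaura sp2–sp3 coupling, in which oxidative addition to the remaining C–Br bond, base-assisted transmetalation of the allylic boronate and σ–π–σ equilibration of the prenylpalladium species under the chelating dppf ligand place palladium on the unhindered primary carbon before reductive elimination, so the linear 3-methylbut-2-enyl group should result, moderate temperature and short reaction time limiting base-induced opening of ring C.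

**Compound list**

1 | 3'-bromo-4'-hydroxyacetophenone | CC(=O)c1ccc(O)c(Br)c1 | starting material
2 | 1-(3-bromo-4-hydroxy-5-iodophenyl)ethanone | CC(=O)c1cc(Br)c(O)c(I)c1 | intermediate
3 | 1-(3-bromo-5-iodo-4-methoxyphenyl)ethanone | CC(=O)c1cc(Br)c(OC)c(I)c1 | intermediate
4 | ethyl 3-(3-bromo-5-iodo-4-methoxyphenyl)-3-oxopropanoate | CCOC(=O)CC(=O)c1cc(Br)c(OC)c(I)c1 | intermediate
5 | ethyl (3R)-3-(3-bromo-5-iodo-4-methoxyphenyl)-3-hydroxypropanoate | CCOC(=O)C[C@@H](O)c1cc(Br)c(OC)c(I)c1 | intermediate
6 | phloroglucinol (benzene-1,3,5-triol) | Oc1cc(O)cc(O)c1 | starting material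
7 | [(1R)-1-(3-bromo-5-iodo-4-methoxyphenyl)-3-ethoxy-3-oxopropoxy]triphenylphosphonium 3,5-dihydroxyphenoxide | CCOC(=O)C[C@@H](O[P+](c1ccccc1)(c1ccccc1)c1ccccc1)c1cc(Br)c(OC)c(I)c1.[O-]c1cc(O)cc(O)c1 | intermediate
8 | ethyl (3S)-3-(3-bromo-5-iodo-4-methoxyphenyl)-3-(3,5-dihydroxyphenoxy)propanoate | CCOC(=O)C[C@H](Oc1cc(O)cc(O)c1)c1cc(Br)c(OC)c(I)c1 | intermediate
9 | (3S)-3-(3-bromo-5-iodo-4-methoxyphenyl)-3-(3,5-dihydroxyphenoxy)propanoic acid | OC(=O)C[C@H](Oc1cc(O)cc(O)c1)c1cc(Br)c(OC)c(I)c1 | intermediate
10 | (3S)-3-(3-bromo-5-iodo-4-methoxyphenyl)-3-(3,5-dihydroxyphenoxy)propanoic methanesulfonic anhydride | CS(=O)(=O)OC(=O)C[C@H](Oc1cc(O)cc(O)c1)c1cc(Br)c(OC)c(I)c1 | intermediate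
11 | (2S)-2-(3-bromo-5-iodo-4-methoxyphenyl)-5,7-dihydroxychroman-4-one | COc1c(I)cc([C@@H]2CC(=O)c3c(O)cc(O)cc3O2)cc1Br | intermediate
12 | 2-methylbut-3-en-2-ol | CC(C)(O)C=C | starting material
13 | (2S)-2-{3-bromo-5-[(E)-3-hydroxy-3-methylbut-1-enyl]-4-methoxyphenyl}-5,7-dihydroxychroman-4-one | COc1c(/C=C/C(C)(C)O)cc([C@@H]2CC(=O)c3c(O)cc(O)cc3O2)cc1Br | intermediate
14 | 3-methylbut-2-enylboronic acid pinacol ester | CC(C)=CCB1OC(C)(C)C(C)(C)O1 | starting material
15 | (2S)-5,7-dihydroxy-2-{3-[(E)-3-hydroxy-3-methylbut-1-enyl]-4-methoxy-5-(3-methylbut-2-enyl)phenyl}chroman-4-one | COc1c(/C=C/C(C)(C)O)cc([C@@H]2CC(=O)c3c(O)cc(O)cc3O2)cc1CC=C(C)C | target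

**Step count**

Total: 9 steps. Longest linear sequence: 9 steps (1 to 15).

**Steps most likely to fail**

Step 5 (Mitsunobu etherification). The hydrazide anion may remove an α-hydrogen of the activated ester faster than the phenol substitutes, so that the carbinol is lost by elimination to the cinnamate; a second alkylation of phloroglucinol is a lesser concern. The fallback sets out from 5 and comes back at 9. It moves the substitution to the alcohol oxidation level, where no acidic α-hydrogen is present.
- LiBH4 in THF should reduce 5 to (1R)-1-(3-bromo-5-iodo-4-methoxyphenyl)propane-1,3-diol F1.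
- TBSCl and imidazole at 0 °C should silylate only the primary hydroxyl, giving (1R)-1-(3-bromo-5-iodo-4-methoxyphenyl)-3-(tert-butyldimethylsilyloxy)propan-1-ol F2.
- Mitsunobu reaction (PPh3, DIAD, THF) of F2 with 3,5-bis(tert-butyldimethylsilyloxy)phenol F3, prepared from 6 with two equivalents of TBSCl, should give with inversion tert-butyl{(3S)-3-(3-bromo-5-iodo-4-methoxyphenyl)-3-[3,5-bis(tert-butyldimethylsilyloxy)phenoxy]propoxy}dimethylsilane F4.
- Camphorsulfonic acid in MeOH/CH2Cl2 at 0 °C should cleave only the alkyl silyl ether, giving (3S)-3-(3-bromo-5-iodo-4-methoxyphenyl)-3-[3,5-bis(tert-butyldimethylsilyloxy)phenoxy]propan-1-ol F5.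
- TEMPO (catalytic) with PhI(OAc)2 in aqueous MeCN should oxidise the primary alcohol to (3S)-3-(3-bromo-5-iodo-4-methoxyphenyl)-3-[3,5-bis(tert-butyldimethylsilyloxy)phenoxy]propanoic acid F6, the silylated ring being shielded from oxidation.
- Et3N·3HF in THF then frees the two phenols and delivers 9, from which step 7 continues unchanged.

Step 7 (ring closure). In the strongly acidic medium the benzylic C–O bond may ionise, or the activated acid may undergo retro-oxa-Michael cleavage, so that phloroglucinol is lost or recombines without stereocontrol and enantiomeric purity erodes; sulfonylation or intermolecular acylation of the free phenols may also compete. The fallback sets out from 9 and comes back at 11. It keeps the same C4–C4a closure but runs it from an isolated acid chloride with masked phenols and a Lewis acid at low temperature.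
- TBSCl (3.3 equiv) and imidazole in DMF should give tert-butyldimethylsilyl (3S)-3-(3-bromo-5-iodo-4-methoxyphenyl)-3-[3,5-bis(tert-butyldimethylsilyloxy)phenoxy]propanoate F7.
- (COCl)2 with catalytic DMF in CH2Cl2 at 0 °C should convert the silyl ester directly, under neutral conditions, into (3S)-3-(3-bromo-5-iodo-4-methoxyphenyl)-3-[3,5-bis(tert-butyldimethylsilyloxy)phenoxy]propanoyl chloride F8.
- SnCl4 (1.1 equiv) in CH2Cl2 at −78 °C should close ring C to (2S)-2-(3-bromo-5-iodo-4-methoxyphenyl)-5,7-bis(tert-butyldimethylsilyloxy)chroman-4-one F9.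
- Et3N·3HF in THF removes the silyl groups (any partly desilylated material converges here) and gives 11.

Step 9 (Suzuki prenylation). Reductive elimination may occur through the tertiary allyl terminus, giving the reverse-prenyl isomer, and heating with aqueous phosphate may open ring C to the chalcone and scramble C2. The fallback sets out from 13 and comes back at 15. It replaces the boron reagent and base by a Stille coupling under neutral conditions: tributyl(3-methylbut-2-enyl)stannane, Pd(PPh3)4, DMF, 90 °C. No base is present, and no further compound is made (F0).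

**Further compounds**

F1 | step 5 | (1R)-1-(3-bromo-5-iodo-4-methoxyphenyl)propane-1,3-diol | OCC[C@@H](O)c1cc(Br)c(OC)c(I)c1
F2 | step 5 | (1R)-1-(3-bromo-5-iodo-4-methoxyphenyl)-3-(tert-butyldimethylsilyloxy)propan-1-ol | CC(C)(C)[Si](C)(C)OCC[C@@H](O)c1cc(Br)c(OC)c(I)c1
F3 | step 5 | 3,5-bis(tert-butyldimethylsilyloxy)phenol | CC(C)(C)[Si](C)(C)Oc1cc(O)cc(O[Si](C)(C)C(C)(C)C)c1
F4 | step 5 | tert-butyl{(3S)-3-(3-bromo-5-iodo-4-methoxyphenyl)-3-[3,5-bis(tert-butyldimethylsilyloxy)phenoxy]propoxy}dimethylsilane | CC(C)(C)[Si](C)(C)OCC[C@H](Oc1cc(O[Si](C)(C)C(C)(C)C)cc(O[Si](C)(C)C(C)(C)C)c1)c1cc(Br)c(OC)c(I)c1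
F5 | step 5 | (3S)-3-(3-bromo-5-iodo-4-methoxyphenyl)-3-[3,5-bis(tert-butyldimethylsilyloxy)phenoxy]propan-1-ol | OCC[C@H](Oc1cc(O[Si](C)(C)C(C)(C)C)cc(O[Si](C)(C)C(C)(C)C)c1)c1cc(Br)c(OC)c(I)c1
F6 | step 5 | (3S)-3-(3-bromo-5-iodo-4-methoxyphenyl)-3-[3,5-bis(tert-butyldimethylsilyloxy)phenoxy]propanoic acid | OC(=O)C[C@H](Oc1cc(O[Si](C)(C)C(C)(C)C)cc(O[Si](C)(C)C(C)(C)C)c1)c1cc(Br)c(OC)c(I)c1
F7 | step 7 | tert-butyldimethylsilyl (3S)-3-(3-bromo-5-iodo-4-methoxyphenyl)-3-[3,5-bis(tert-butyldimethylsilyloxy)phenoxy]propanoate | CC(C)(C)[Si](C)(C)OC(=O)C[C@H](Oc1cc(O[Si](C)(C)C(C)(C)C)cc(O[Si](C)(C)C(C)(C)C)c1)c1cc(Br)c(OC)c(I)c1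
F8 | step 7 | (3S)-3-(3-bromo-5-iodo-4-methoxyphenyl)-3-[3,5-bis(tert-butyldimethylsilyloxy)phenoxy]propanoyl chloride | ClC(=O)C[C@H](Oc1cc(O[Si](C)(C)C(C)(C)C)cc(O[Si](C)(C)C(C)(C)C)c1)c1cc(Br)c(OC)c(I)c1
F9 | step 7 | (2S)-2-(3-bromo-5-iodo-4-methoxyphenyl)-5,7-bis(tert-butyldimethylsilyloxy)chroman-4-one | COc1c(I)cc([C@@H]2CC(=O)c3c(O[Si](C)(C)C(C)(C)C)cc(O[Si](C)(C)C(C)(C)C)cc3O2)cc1Br
F0 | step 9 | none | none
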